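- A rate of 1.67 /h was the first thing I read, from the Z and L already standing at 0.417 h in Sunday's run, so D lasted on average 0.600 h before it became Z.

| flask | D | X | remark | time |
|---|---|---|---|---|
| Sunday's | 0.050 M | 1.1 equiv | run made earlier |  |
| Thursday's | 0.070 M | 1.1 equiv | run made earlier |  |
| Friday's | 0.11 M | 1.1 equiv | run made earlier |  |
| Tuesday's | 0.050 M | 0.55 equiv | run made earlier |  |
| cedar | 0.050 M | 1.10 equiv | one stirred flow tank at steady state, fed with the mixture as stated, mean residence time 8.0 h |  |
| larch | 0.050 M | 1.10 equiv | plug flow through a tube for 8.0 h, no back-mixing | 8.0 h |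
| oak | 0.050 M | 1.10 equiv | everything together in a closed stirred flask, run for 8.0 h | 8.0 h |
| elm | 0.050 M (fed, over 6.40 h) | 1.10 equiv | all but D at the start; D goes in evenly over 6.40 h, the run ends at 8.0 h | 8.0 h |

- Sunday's (time / h: Z / %, L / %): 0.417: 49.7, 0.4; 0.667: 65.4, 1.1; 1.33: 84.1, 1.9; 2.50: 85.3, 3.9; 5.00: 72.2, 8.1
- Thursday's (time / h: Z / %, L / %): 0.500: 56.4, 0; 1.50: 84.1, 2.9; 3.00: 81.2, 6.5; 5.00: 70.1, 9.8; 6.00: 63.8, 12.5
- Friday's (time / h: Z / %, L / %): 1.33: 82.2, 2.8; 2.50: 81.4, 6.6; 4.00: 70.2, 12.6; 5.00: 64.7, 15.6; 6.00: 59.4, 16.5
- Tuesday's (time / h: Z / %, L / %): 0.500: 56.5, 0.3; 1.00: 79.5, 0.9; 2.00: 88.2, 2.0; 3.00: 84.5, 2.2; 6.00: 70.5, 4.5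

(standard deviation of a reading: 0.5 percentage points)

- the stated concentrations are those of everything mixed, before any reaction; amounts are the same in each set-up
- what was read earlier has a scatter of 0.5 percentage points, one standard deviation
- the feed brings no volume worth counting
- the earlier runs were made in a closed, stirred flask
- a reading or a percentage of L counts all its forms, free or not

* the set-up with the highest amount of Z at the outlet or at the end, in percent of the D put in ("none" if the first two lie within 2 percentage points) (cedar / larch / oak / elm / none)
* amount of Z at the outlet or at the end, in percent of the D put in, cedar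
* amount of Z at the outlet or at the end, in percent of the D put in, larch
* amount of Z at the outlet or at the end, in percent of the D put in, oak
* amount of Z at the outlet or at the end, in percent of the D put in, elm

- Sunday's run has the charge of the four new set-ups, so I used its last reading, 72.2% of Z at 5.00 h. Z had stood there on average for 4.40 h, which gave a lifetime of Z at this charge, taken as pseudo-first-order, of 13.5 h. That is far longer than the life of D.
- My rule of thumb was that the share of Z at the end is the exponential of minus its mean age over that lifetime, the age being the end time less the mean feeding time less the life of D.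
- For oak and larch, which share one history, the age was 7.40 h, giving 57.8%.
- In elm, D enters on average at half the dosing time, so the age was 4.20 h, giving 73.3%.
- The rule gives each flask one age, so I held the spread of ages against the lifetime. In elm the ratio of half the dosing time to the lifetime was 0.237, but in cedar the ages spread as wide as their mean, and the ratio was 0.593.
- There I dropped the rule for a tank balance. Its Z step kept 62.8% where the exponential kept 55.3%, but I reckoned 6.96% of D unconverted, which gave cedar 58.4%.
- The forecast, built on “an X-driven path to L plus a first-order leak”, named elm, with 58.6% for cedar, 58% for larch, 58% for oak and 73.4% for elm, at most 0.18 percentage points from mine.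

    D → Z (k = 1.70 /h)
    X + Z → L (k = 0.390 /M/h)
    2 Z → E (k = 0.0410 /M/h)
    X + L ⇌ J, settled at all times (K = 34.0 /M)
    Z → Q (k = 0.0510 /h)

- Elm gave 73.4%, against 58.1% for oak, 58.1% for larch and 59.1% for cedar, so elm came out ahead. In oak, Z moved by 5 points when the end shifted from 8.0 h to 9.27 h. With the lifetime of 13.5 h, that later end gives 52.6%, which is 5.2 points below my figure for oak.

The earlier runs and the new flask are calculated for substances that don't exist.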